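Monday's run and Tuesday's run are the same closed flask apart from the second reagent, charged at 1.2 equiv and 2.7 equiv. At 12.0 min, target and isomer of the product together reach 57.1% on Monday and 88.6% on Tuesday, which is more. Yet the share of target in that sum reads 35.6% and 36.9%, a gap that a scatter of 1 percentage point per reading can cover on sums of this size.

| flask | starting material | partner | second reagent | remark | time |
|---|---|---|---|---|---|
| Saturday's | 0.20 M | 4 equiv | 1.8 equiv | run made earlier |  |
| Monday's | 0.20 M | 4 equiv | 1.2 equiv | run made earlier |  |
| Tuesday's | 0.20 M | 4 equiv | 2.7 equiv | run made earlier |  |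
| Thursday's | 0.20 M | 8 equiv | 1.8 equiv | run made earlier |  |
| maple | 0.20 M (fed, over 8.00 min) | 4.00 equiv | 1.80 equiv | a stirred flask in which starting material is dosed at a steady rate over 8.00 min without added volume, worked up at 10 min | 10 min |
| cedar | 0.20 M | 4.00 equiv (fed, over 8.00 min) | 1.80 equiv | a stirred flask in which partner is dosed at a steady rate over 8.00 min without added volume, worked up at 10 min | 10 min |
| larch | 0.20 M | 4.00 equiv | 1.80 equiv | one stirred flow tank at steady state, fed with the mixture as stated, mean residence time 10 min |  |
| birch | 0.20 M | 4.00 equiv | 1.80 equiv | everything together in a closed stirred flask, run for 10 min | 10 min |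

| run | time / min | target / % | isomer of the product / % |
|---|---|---|---|
| Saturday's | 0.833 | 6.4 | 3.5 |
| Saturday's | 1.33 | 8.7 | 6.1 |
| Saturday's | 2.00 | 12.2 | 12.7 |
| Saturday's | 3.00 | 12.8 | 18.4 |
| Saturday's | 4.00 | 15.0 | 26.7 |
| Saturday's | 6.00 | 20.8 | 30.0 |
| Saturday's | 10.0 | 24.4 | 41.6 |
| Monday's | 1.00 | 4.9 | 3.7 |
| Monday's | 1.33 | 5.9 | 5.4 |
| Monday's | 2.00 | 7.7 | 9.9 |
| Monday's | 3.00 | 11.6 | 12.5 |
| Monday's | 5.00 | 14.0 | 21.2 |
| Monday's | 8.00 | 17.6 | 28.7 |
| Monday's | 12.0 | 20.3 | 36.8 |
| Tuesday's | 1.00 | 9.7 | 7.7 |
| Tuesday's | 1.33 | 11.5 | 10.6 |
| Tuesday's | 2.00 | 14.2 | 18.4 |
| Tuesday's | 3.00 | 18.1 | 27.4 |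
| Tuesday's | 5.00 | 25.3 | 37.6 |
| Tuesday's | 8.00 | 29.2 | 48.3 |
| Tuesday's | 12.0 | 32.7 | 55.9 |
| Thursday's | 2.50 | 12.7 | 16.8 |
| Thursday's | 5.00 | 19.0 | 27.3 |
| Thursday's | 8.00 | 21.8 | 37.8 |
| Thursday's | 10.0 | 25.2 | 43.2 |
| Thursday's | 12.0 | 27.9 | 46.0 |

(readings scatter by 1 percentage point)

- the stated concentrations are those of everything mixed, before any reaction; amounts are the same in each set-up
- the feed brings no volume worth counting
- the earlier runs were made in a closed, stirred flask

- the set-up with the highest share of target in all that became target or isomer of the product, at the outlet or at the end ("none" if the first two lie within 2 percentage points) (maple / cedar / larch / birch / none)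
- share of target in all that became target or isomer of the product, at the outlet or at the end, maple
- share of target in all that became target or isomer of the product, at the outlet or at the end, cedar
- share of target in all that became target or isomer of the product, at the outlet or at the end, larch
- share of target in all that became target or isomer of the product, at the outlet or at the end, birch

The last reading of each earlier run, pooled, gives a resting share of target, the equilibrium share of an exchange between target and isomer of the product:

36.9%

Early readings stand above it. While making runs steadily, the surplus, as a fraction of what the share can still lose, is the lifetime divided by the age of the flask. Tuesday's first reading therefore gives, with the scatter of a reading, the exchange lifetime, or relaxation time, the mean time in which fresh target loses its surplus: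

0.299 min

Monday's and Tuesday's flasks have lived 40.1 such lifetimes by their last reading, so their shares meet because the lifetime is short against the time. Where making changes slowly against the lifetime, the surplus is about the room above the resting share, times the lifetime, times the rate of making per amount made. In larch that rate is the washout, and in birch it is read from the last interval of Saturday's run, which has birch's charges, 0.0576 min⁻¹:

larch: 38.7%
birch: 38.0%

These two lie 0.70 points apart and the margin is 2 points. I have no rate of making for maple and cedar at this point, but I expect them beside these two, so my choice is none.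

The forecast gave 38.8% for maple, 37.4% for cedar, 38.6% for larch, 37.4% for birch and best none, reading “target forming first, then equilibrating reversibly with isomer”.

The flasks give 39.1% for maple, 38.2% for cedar, 38.8% for larch and 37.9% for birch, and best is none.

    starting material + partner → intermediate (k = 0.164 L mol⁻¹ s⁻¹)
    second reagent + intermediate → target (k = 0.00708 L mol⁻¹ s⁻¹)
    target ⇌ isomer of the product (K = 1.70, k = 0.0368 s⁻¹)

In birch, the return of isomer of the product to target holds the share up: without that return it falls from 37.9% to 2.13%. The same lifetime of 0.299 min puts larch, reckoned at 38.7%, beside its 38.8%. Cedar made product at 0.0696 min⁻¹ per amount made between the end of its feed and 10 min, so the rule gives 38.2%, and cedar stands at 38.2%.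

(The runs come from a simulation for substances that don't exist, noise included.)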